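**Retrosynthetic overview**

- Target 13 comes from tri-senecioate 12 by selective removal of its two aryl esters. 12 comes from triol 10 and three molecules of 3-methylbut-2-enoyl chloride 11.
- 10 comes from the achiral deoxy compound 9 by enzymatic C–H hydroxylation, which forms the carbinol C–O bond and the only stereocentre. The strategy rests on the side-chain CH2 bonded to furan C4 and to the CH2–CH=C(CH3)2 unit: its two hydrogens are enantiotopic and furylic, hence the weakest C–H bonds of the chain.
- 9 comes from the bis-silyl ether 8, made by Suzuki coupling (furan C2 to benzene C2) of furyl boronate 7 with silyl-protected bromohydroquinone 6.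
- 7 comes from perillene 4 by C–H borylation at the free α position remote from the chain. 4 comes from 3-bromofuran 1 and the Grignard reagent 3 of bromide 2 by Kumada coupling.
- No ring is built: the furan ring (from 1) and the benzene ring (from 5) are bought and joined in step 4.

Key step: step 6

Assumption: the hydroxylase is taken to be the deoxyshikonin hydroxylase paralogue that gives the S (alkannin) series, or a variant of it chosen by screening, because the sense of induction rests on the enzyme alone.

**Step 1**
Reactants: 1 3-bromofuran; 2 5-bromo-2-methylpent-2-ene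
Product: 4 perillene [3-(4-methylpent-3-en-1-yl)furan], via Grignard reagent 3 (not isolated)
Conditions: 2, Mg, THF, 25–40 °C; then 1, NiCl2(dppp) (2 mol%), THF/Et2O, 0 °C to reflux
Reagents that add atoms: none
Why: Kumada–Corriu cross-coupling, in which the primary alkyl Grignard reagent 3 transmetalates to nickel after oxidative addition of 1 and the chelating dppp ligand favours reductive elimination over β-hydride elimination.

**Step 2**
Reactants: 5 2-bromobenzene-1,4-diol (2-bromohydroquinone)
Product: 6 2-bromo-1,4-bis(tert-butyldimethylsilyloxy)benzene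
Conditions: TBSCl (2.4 equiv), imidazole (5 equiv), DMF, 0 °C to rt
Reagents that add atoms: tert-butyldimethylsilyl chloride, CC(C)(C)[Si](C)(C)Cl
Why: Imidazole-promoted silylation of both phenols (two molecules of the silyl chloride) gives ethers that should survive the mild Suzuki coupling and later fall to fluoride without harm to the furan or the alkene.

**Step 3**
Reactants: 4 perillene
Product: 7 4,4,5,5-tetramethyl-2-[4-(4-methylpent-3-en-1-yl)furan-2-yl]-1,3,2-dioxaborolane
Conditions: B2pin2 (0.55 equiv), [Ir(OMe)(cod)]2 (1.5 mol%), 4,4'-di-tert-butyl-2,2'-bipyridine (3 mol%), hexane, rt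
Reagents that add atoms: bis(pinacolato)diboron, CC1(C)OB(OC1(C)C)B1OC(C)(C)C(C)(C)O1
Why: Iridium-catalysed aromatic C–H borylation is sterically governed, so a 3-substituted furan should react at the α position remote from the substituent (C5), while the trisubstituted alkene should stay inert at room temperature.

**Step 4**
Reactants: 7 furyl boronate; 6 2-bromo-1,4-bis(tert-butyldimethylsilyloxy)benzene
Product: 8 2-[2,5-bis(tert-butyldimethylsilyloxy)phenyl]-4-(4-methylpent-3-en-1-yl)furan
Conditions: Pd(OAc)2 (2 mol%), SPhos (4 mol%), K3PO4 (2 M aq.), THF, 50 °C, degassed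
Reagents that add atoms: none
Why: Suzuki–Miyaura coupling, in which the electron-rich SPhos ligand speeds oxidative addition to the ortho-substituted, electron-rich bromide 6 and transmetalation, so coupling should outrun protodeboronation of the 2-furyl boronate.

**Step 5**
Reactants: 8 bis-silyl ether
Product: 9 2-[4-(4-methylpent-3-en-1-yl)furan-2-yl]benzene-1,4-diol
Conditions: Bu4NF (2.5 equiv), AcOH (2.5 equiv), THF, 0 °C, argon
Reagents that add atoms: none
Why: Fluoride-mediated desilylation of the two aryl silyl ethers, with acetic acid protonating the phenoxides so that the hydroquinone is released without base-promoted air oxidation and the furan and alkene are untouched.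

**Step 6**
Reactants: 9 2-[4-(4-methylpent-3-en-1-yl)furan-2-yl]benzene-1,4-diol
Product: 10 (S)-2-[4-(1-hydroxy-4-methylpent-3-en-1-yl)furan-2-yl]benzene-1,4-diol
Conditions: recombinant S-series deoxyshikonin hydroxylase (cytochrome P450, CYP82AR subfamily) with NADPH–cytochrome P450 reductase (yeast microsomes), NADP+ (cat.), D-glucose, glucose dehydrogenase, catalase, sodium ascorbate (NaC6H7O6), O2 (air), KH2PO4/K2HPO4 buffer pH 7.5, DMSO (2% v/v), 30 °C
Reagents that add atoms: dioxygen, O=O
Why: Proposed new method: the oxoiron porphyrin radical cation of the enzyme (iron formally tetravalent, formed from O2 and two electrons passed from NADPH through the reductase) abstracts the pro-S hydrogen of the CH2 on furan C4, and the furylic radical recombines with the iron-bound hydroxyl on the same face (radical rebound), so the C–O bond forms with retention and gives the S carbinol. The closest known reaction type is the cytochrome P450 hydroxylation of the same side-chain CH2 in deoxyshikonin to alkannin or shikonin, together with benzylic hydroxylations by engineered P450 enzymes; it has not been shown on a 2-arylfuran. No ring is closed. The new stereocentre is controlled only by the chiral active site, which presents one of the two enantiotopic hydrogens to the oxidant, the substrate being achiral. The step needs site selectivity for the furylic CH2 over the allylic CH2, the methyl groups, the trisubstituted alkene, the furan and the hydroquinone, and it must stop at the alcohol; the low strength of the furylic C–H bond (radical delocalised into the furan) and the close shape match of 9 to deoxyshikonin (the same 4-methylpent-3-enyl chain on a planar ring next to a para-dioxygenated arene) should secure this, with ascorbate and catalase keeping the hydroquinone reduced.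

**Step 7**
Reactants: 10 (S)-triol; 11 3-methylbut-2-enoyl chloride
Product: 12 (S)-2-{4-[4-methyl-1-(3-methylbut-2-enoyloxy)pent-3-en-1-yl]furan-2-yl}-1,4-phenylene bis(3-methylbut-2-enoate)
Conditions: 3-methylbut-2-enoyl chloride 11 (4 equiv), pyridine, DMAP (10 mol%), CH2Cl2, −10 to 0 °C, argon
Reagents that add atoms: 3-methylbut-2-enoyl chloride (the second and third molecules of 11), CC(C)=CC(Cl)=O
Why: Pyridine/DMAP-mediated acylation (Einhorn-type) consumes three molecules of 11, one for each hydroxyl, so no differentiation is needed at this stage; the weak base should limit vinylketene-mediated deconjugation of the acyl group, and the C–O bond at the stereocentre is not broken, so S is retained.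

**Step 8**
Reactants: 12 tri-senecioate
Product: 13 (S)-1-[5-(2,5-dihydroxyphenyl)furan-3-yl]-4-methylpent-3-en-1-yl 3-methylbut-2-enoate (target)
Conditions: 3-(dimethylamino)propan-1-amine (2.5 equiv), THF, 0 °C to rt, argon; wash with KH2PO4/K2HPO4 buffer pH 6
Reagents that add atoms: none
Why: Chemoselective aminolysis, in which the two aryl esters (phenoxide leaving groups) should react with the primary amine far faster than the secondary alkyl senecioate, conjugate addition is hindered by the β,β-dimethyl group, and the stereocentre is not involved.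

**Compound list**

1 | 3-bromofuran | Brc1ccoc1 | starting material
2 | 5-bromo-2-methylpent-2-ene | CC(C)=CCCBr | starting material
3 | (4-methylpent-3-en-1-yl)magnesium bromide | CC(C)=CCC[Mg]Br | intermediate
4 | perillene, 3-(4-methylpent-3-en-1-yl)furan | CC(C)=CCCc1ccoc1 | intermediate
5 | 2-bromobenzene-1,4-diol | Oc1ccc(O)c(Br)c1 | starting material
6 | 2-bromo-1,4-bis(tert-butyldimethylsilyloxy)benzene | CC(C)(C)[Si](C)(C)Oc1ccc(O[Si](C)(C)C(C)(C)C)c(Br)c1 | intermediate
7 | 4,4,5,5-tetramethyl-2-[4-(4-methylpent-3-en-1-yl)furan-2-yl]-1,3,2-dioxaborolane | CC(C)=CCCc1coc(B2OC(C)(C)C(C)(C)O2)c1 | intermediate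
8 | 2-[2,5-bis(tert-butyldimethylsilyloxy)phenyl]-4-(4-methylpent-3-en-1-yl)furan | CC(C)=CCCc1coc(-c2cc(O[Si](C)(C)C(C)(C)C)ccc2O[Si](C)(C)C(C)(C)C)c1 | intermediate
9 | 2-[4-(4-methylpent-3-en-1-yl)furan-2-yl]benzene-1,4-diol | CC(C)=CCCc1coc(-c2cc(O)ccc2O)c1 | intermediate
10 | (S)-2-[4-(1-hydroxy-4-methylpent-3-en-1-yl)furan-2-yl]benzene-1,4-diol | CC(C)=CC[C@H](O)c1coc(-c2cc(O)ccc2O)c1 | intermediate
11 | 3-methylbut-2-enoyl chloride | CC(C)=CC(Cl)=O | starting material
12 | (S)-2-{4-[4-methyl-1-(3-methylbut-2-enoyloxy)pent-3-en-1-yl]furan-2-yl}-1,4-phenylene bis(3-methylbut-2-enoate) | CC(C)=CC[C@H](OC(=O)C=C(C)C)c1coc(-c2cc(OC(=O)C=C(C)C)ccc2OC(=O)C=C(C)C)c1 | intermediate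
13 | (S)-1-[5-(2,5-dihydroxyphenyl)furan-3-yl]-4-methylpent-3-en-1-yl 3-methylbut-2-enoate | CC(C)=CC[C@H](OC(=O)C=C(C)C)c1coc(-c2cc(O)ccc2O)c1 | target

**Step count**

Total: 8 steps. Longest linear sequence: 7 steps (steps 1, 3, 4, 5, 6, 7, 8); step 2 is on the side branch.

**Steps most likely to fail**

1. Step 6 (the new biocatalytic hydroxylation). The enzyme may not turn over the unnatural furan substrate. It may oxidise elsewhere (allylic methyl hydroxylation, epoxidation of the alkene), remove the other enantiotopic hydrogen, or carry the alcohol on to the ketone. The hydroquinone may also autoxidise during the incubation.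
Fallback by known chemistry, setting out from 1 and coming back to the route at 10: bromine–lithium exchange of 1 (n-BuLi, Et2O, −78 °C) and a DMF quench should give furan-3-carbaldehyde F1. Brown allylation with (−)-Ipc2B(allyl), the reagent from (+)-α-pinene that adds to the Si face of aromatic aldehydes (Et2O, −78 °C; NaOH/H2O2 work-up), should give (S)-1-(furan-3-yl)but-3-en-1-ol F2. Silylation (TBSCl, imidazole, DMF) gives (S)-tert-butyl{[1-(furan-3-yl)but-3-en-1-yl]oxy}dimethylsilane F3. Cross-metathesis with 2-methylbut-2-ene (second-generation Grubbs catalyst, 40 °C) turns the allyl terminus into the prenyl-type alkene of (S)-tert-butyl{[1-(furan-3-yl)-4-methylpent-3-en-1-yl]oxy}dimethylsilane F4. Borylation under the conditions of step 3 gives the furyl boronate F5, Suzuki coupling with 6 under the conditions of step 4 gives the tris-silyl ether F6, and Bu4NF/AcOH in THF removes all three silyl groups to give 10.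

2. Step 8 (selective aminolysis). The hindered aryl ester next to the furan may cleave too slowly, so that forcing conditions begin to attack the furylic ester. The freed hydroquinone may be air-oxidised under the basic amine. Deconjugated acyl groups carried over from step 7 would also show up here.
Fallback, setting out from 10 and coming back at 13: phenoxide-selective Schotten–Baumann acetylation (Ac2O, aqueous NaOH, THF, 0 °C, argon) should give (S)-2-[4-(1-hydroxy-4-methylpent-3-en-1-yl)furan-2-yl]-1,4-phenylene diacetate F7 with the alcohol free. Acylation of that alcohol with 11 (pyridine, CH2Cl2, 0 °C, no DMAP) gives the mixed ester (S)-2-{4-[4-methyl-1-(3-methylbut-2-enoyloxy)pent-3-en-1-yl]furan-2-yl}-1,4-phenylene diacetate F8. Hydrazine acetate in DMF at 0 °C then removes only the two far more labile aryl acetates and gives 13.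

3. Step 3 (C–H borylation). Borylation may compete at C2 next to the chain, a second boryl group may be introduced, and the 2-furyl boronate may protodeboronate during isolation.
Fallback, setting out from 4 and coming back at 8: deprotonation with the hindered base lithium 2,2,6,6-tetramethylpiperidide (THF, −78 to −40 °C) at the unhindered α position should give [4-(4-methylpent-3-en-1-yl)furan-2-yl]lithium F9. Transmetalation with ZnCl2 gives chloro[4-(4-methylpent-3-en-1-yl)furan-2-yl]zinc F10. Negishi coupling with 6 (Pd(OAc)2, SPhos, THF, rt to 50 °C) gives 8 directly, so no boronate is handled.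

**Further compounds**

F1 | step 6 | furan-3-carbaldehyde | O=Cc1ccoc1
F2 | step 6 | (S)-1-(furan-3-yl)but-3-en-1-ol | C=CC[C@H](O)c1ccoc1
F3 | step 6 | (S)-tert-butyl{[1-(furan-3-yl)but-3-en-1-yl]oxy}dimethylsilane | C=CC[C@H](O[Si](C)(C)C(C)(C)C)c1ccoc1
F4 | step 6 | (S)-tert-butyl{[1-(furan-3-yl)-4-methylpent-3-en-1-yl]oxy}dimethylsilane | CC(C)=CC[C@H](O[Si](C)(C)C(C)(C)C)c1ccoc1
F5 | step 6 | (S)-tert-butyldimethyl{[4-methyl-1-(5-(4,4,5,5-tetramethyl-1,3,2-dioxaborolan-2-yl)furan-3-yl)pent-3-en-1-yl]oxy}silane | CC(C)=CC[C@H](O[Si](C)(C)C(C)(C)C)c1coc(B2OC(C)(C)C(C)(C)O2)c1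
F6 | step 6 | (S)-2-[2,5-bis(tert-butyldimethylsilyloxy)phenyl]-4-[1-(tert-butyldimethylsilyloxy)-4-methylpent-3-en-1-yl]furan | CC(C)=CC[C@H](O[Si](C)(C)C(C)(C)C)c1coc(-c2cc(O[Si](C)(C)C(C)(C)C)ccc2O[Si](C)(C)C(C)(C)C)c1
F7 | step 8 | (S)-2-[4-(1-hydroxy-4-methylpent-3-en-1-yl)furan-2-yl]-1,4-phenylene diacetate | CC(C)=CC[C@H](O)c1coc(-c2cc(OC(C)=O)ccc2OC(C)=O)c1
F8 | step 8 | (S)-2-{4-[4-methyl-1-(3-methylbut-2-enoyloxy)pent-3-en-1-yl]furan-2-yl}-1,4-phenylene diacetate | CC(C)=CC[C@H](OC(=O)C=C(C)C)c1coc(-c2cc(OC(C)=O)ccc2OC(C)=O)c1
F9 | step 3 | [4-(4-methylpent-3-en-1-yl)furan-2-yl]lithium | [Li]c1cc(CCC=C(C)C)co1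
F10 | step 3 | chloro[4-(4-methylpent-3-en-1-yl)furan-2-yl]zinc | Cl[Zn]c1cc(CCC=C(C)C)co1
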